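**Retrosynthetic overview**

1. The C14–O bond is made last. Allylic C–H hydroxylation (ene reaction, then [2,3] shift) of the all-ring-trans germacranolide 19 installs the CH2OH and at the same time turns C1=C10 into the ring-cis geometry of the target. C14 is therefore carried as a methyl group throughout.
2. The ten-membered carbocycle (C7–C8) and the γ-lactone (C8–O–C12) close together from acyclic bromo aldehyde 16 by a catalytic asymmetric chromium allylation–lactonisation. This is the only ring-forming step and sets C7 and C8.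
3. The side chain is joined early through the C15–O ester bond (alcohol 10 + enantiopure acid 11); its stereocentre is bought, not made.
4. C4=C5 geometry comes from anti-carbomagnesiation of propargyl alcohol followed by allylation. The acrylate unit comes from cross-metathesis. C1=C10 geometry comes from carboalumination of alkyne 1.

Assumption: (2R)-3-chloro-2-hydroxy-2-methylpropanoic acid (11) is taken as a catalogue compound sold as the single enantiomer; locants C1–C15 follow germacrane numbering of the target (lactone on C7/C8, C12 carbonyl, C13 exo-methylene, C14 on C10, C15 on C4).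

**Route**

Step 1
Reactants: 1 tert-butyl(but-3-yn-1-yloxy)dimethylsilane
Product: 4 (3E)-6-{[tert-butyl(dimethyl)silyl]oxy}-4-methylhex-3-en-1-ol, via alkenyldimethylalane 2 (not isolated), via lithium alkenylalanate 3 (not isolated)
Conditions: Me3Al (2.5 equiv), Cp2ZrCl2 (0.25 equiv), CH2Cl2, 0 °C to rt; volatiles removed; n-BuLi (1.1 equiv), THF/hexane, −78 °C; oxirane (3 equiv), −78 °C to rt; aqueous work-up
Reagents that add atoms: trimethylaluminium, C[Al](C)C; oxirane, C1CO1
Why: Zirconium-catalysed carboalumination (Negishi) adds CH3 and Al syn across the terminal alkyne with CH3 on the internal carbon, and the lithium alanate opens oxirane with retention at the alkenyl carbon, which fixes the C1=C10 alkene as E with the future C14 methyl cis to the new chain.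

Step 2
Reactants: 4 (3E)-6-{[tert-butyl(dimethyl)silyl]oxy}-4-methylhex-3-en-1-ol
Product: 5 {[(3E)-6-bromo-3-methylhex-3-en-1-yl]oxy}(tert-butyl)dimethylsilane
Conditions: CBr4, PPh3, CH2Cl2, 0 °C
Reagents that add atoms: carbon tetrabromide, BrC(Br)(Br)Br
Why: Appel bromination replaces the primary hydroxyl by bromide through SN2 attack on the alkoxyphosphonium ion and leaves the silyl ether and the trisubstituted alkene alone.

Step 3
Reactants: 5 {[(3E)-6-bromo-3-methylhex-3-en-1-yl]oxy}(tert-butyl)dimethylsilane; 6 prop-2-yn-1-ol; 7 3-bromoprop-1-ene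
Product: 10 (2Z)-2-[(3E)-6-{[tert-butyl(dimethyl)silyl]oxy}-4-methylhex-3-en-1-yl]hexa-2,5-dien-1-ol, via alkylmagnesium bromide 8 (not isolated), via cyclic alkenylmagnesium alkoxide 9 (not isolated)
Conditions: 5, Mg, Et2O, reflux; added to 6 (pre-treated with EtMgBr, 1.0 equiv) and CuI (10 mol%), Et2O, 0 °C to rt; then 7 (3 equiv), 0 °C to rt; aq. NH4Cl
Reagents that add atoms: none
Why: Copper-catalysed, alkoxide-directed anti-carbomagnesiation of propargyl alcohol puts the alkyl group on the carbon next to CH2O and magnesium trans to it in a five-membered chelate, and copper-mediated allylation of this alkenylmagnesium with retention therefore sets the C4=C5 alkene with C15 and C6 cis, as the target needs.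

Step 4
Reactants: 10 (2Z)-2-[(3E)-6-{[tert-butyl(dimethyl)silyl]oxy}-4-methylhex-3-en-1-yl]hexa-2,5-dien-1-ol; 11 (2R)-3-chloro-2-hydroxy-2-methylpropanoic acid
Product: 12 (2Z)-2-[(3E)-6-{[tert-butyl(dimethyl)silyl]oxy}-4-methylhex-3-en-1-yl]hexa-2,5-dien-1-yl (2R)-3-chloro-2-hydroxy-2-methylpropanoate
Conditions: EDC (1.6 equiv), DMAP (0.2 equiv), CH2Cl2, 0 °C to rt
Reagents that add atoms: none
Why: Carbodiimide (Steglich) esterification acylates the primary allylic alcohol while the hindered tertiary hydroxyl of the acid does not compete, and the purchased (R) stereocentre is not involved.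

Step 5
Reactants: 12 (2Z)-2-[(3E)-6-{[tert-butyl(dimethyl)silyl]oxy}-4-methylhex-3-en-1-yl]hexa-2,5-dien-1-yl (2R)-3-chloro-2-hydroxy-2-methylpropanoate; 13 methyl 2-(bromomethyl)prop-2-enoate
Product: 14 methyl (2Z,5Z,9E)-2-(bromomethyl)-12-{[tert-butyl(dimethyl)silyl]oxy}-6-({[(2R)-3-chloro-2-hydroxy-2-methylpropanoyl]oxy}methyl)-10-methyldodeca-2,5,9-trienoate
Conditions: 13 (5 equiv), second-generation Hoveyda–Grubbs catalyst RuCl2(H2IMes)(=CH-C6H4-2-OiPr) (10 mol%), 1,4-benzoquinone (20 mol%), CH2Cl2, 40 °C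
Reagents that add atoms: none
Why: Olefin cross-metathesis takes place only at the monosubstituted terminal alkene (both trisubstituted alkenes are inert to the catalyst) and joins it to the excess 1,1-disubstituted acrylate to give the trisubstituted enoate with the ester trans to the chain, the benzoquinone suppressing hydride-induced migration of the skipped diene.

Step 6
Reactants: 14 methyl (2Z,5Z,9E)-2-(bromomethyl)-12-{[tert-butyl(dimethyl)silyl]oxy}-6-({[(2R)-3-chloro-2-hydroxy-2-methylpropanoyl]oxy}methyl)-10-methyldodeca-2,5,9-trienoate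
Product: 15 methyl (2Z,5Z,9E)-2-(bromomethyl)-6-({[(2R)-3-chloro-2-hydroxy-2-methylpropanoyl]oxy}methyl)-12-hydroxy-10-methyldodeca-2,5,9-trienoate
Conditions: 48% aq. HF, MeCN, 0 °C
Reagents that add atoms: none
Why: Acidic fluoride removes the primary silyl ether (desilylation) without any amine or base, so the activated allylic bromide, the chlorohydrin and both esters are kept.

Step 7
Reactants: 15 methyl (2Z,5Z,9E)-2-(bromomethyl)-6-({[(2R)-3-chloro-2-hydroxy-2-methylpropanoyl]oxy}methyl)-12-hydroxy-10-methyldodeca-2,5,9-trienoate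
Product: 16 methyl (2Z,5Z,9E)-2-(bromomethyl)-6-({[(2R)-3-chloro-2-hydroxy-2-methylpropanoyl]oxy}methyl)-10-methyl-12-oxododeca-2,5,9-trienoate
Conditions: Dess–Martin periodinane (1.3 equiv), NaHCO3, CH2Cl2, 0 °C; used at once
Reagents that add atoms: none
Why: Dess–Martin oxidation stops at the aldehyde under buffered, non-basic conditions, which keeps the β,γ-alkene from moving into conjugation and does not touch the tertiary alcohol.

Step 8
Reactants: 16 methyl (2Z,5Z,9E)-2-(bromomethyl)-6-({[(2R)-3-chloro-2-hydroxy-2-methylpropanoyl]oxy}methyl)-10-methyl-12-oxododeca-2,5,9-trienoate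
Product: 19 (7R,8S)-15-{[(2R)-3-chloro-2-hydroxy-2-methylpropanoyl]oxy}germacra-1(10),4,11(13)-trien-12,8-olide (trans-fused lactone; C1=C10 and C4=C5 both ring-trans), via macrocyclic silyl ether 17 (not isolated), via macrocyclic hydroxy ester 18 (not isolated)
Conditions: CrCl2 (15 mol%), chiral 1,8-bis(oxazolinyl)carbazole ligand (18 mol%, antipode chosen for Re-face addition), Mn powder (3 equiv), Me3SiCl (2 equiv), i-Pr2NEt (0.3 equiv), THF/MeCN, rt, slow addition of 16 (final 3 mM); then 1 M HCl, THF, rt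
Reagents that add atoms: none
Why: Proposed new method: a catalytic enantioselective intramolecular Nozaki–Hiyama–Kishi-type 2-(alkoxycarbonyl)allylation in which Mn keeps a ligand-bound chromium centre divalent, two such centres convert the allylic bromide into a γ-substituted allylchromium species that equilibrates to its E form and adds through a closed chair transition state to the Re face of the tethered aldehyde (anti addition, so H7 and H8 end up trans), Me3SiCl frees the trivalent chromium alkoxide for turnover, and acid then cleaves the silyl ether and closes the γ-lactone by O-acylation; the closest known reactions are the intermolecular chromium-catalysed asymmetric 2-(alkoxycarbonyl)allylation of aldehydes to α-methylene-γ-butyrolactones and the stoichiometric CrCl2-mediated Barbier macrocyclisation used for germacranolides.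

Step 9
Reactants: 19 (7R,8S)-15-{[(2R)-3-chloro-2-hydroxy-2-methylpropanoyl]oxy}germacra-1(10),4,11(13)-trien-12,8-olide
Product: 20 (7R,8S)-15-{[(2R)-3-chloro-2-hydroxy-2-methylpropanoyl]oxy}-14-hydroxygermacra-1(10),4,11(13)-trien-12,8-olide (C1=C10 ring-cis, C4=C5 ring-trans; CNP0239315.1)
Conditions: SeO2 (0.5 equiv), t-BuOOH (70% aq., 3 equiv), CH2Cl2, rt
Reagents that add atoms: tert-butyl hydroperoxide, CC(C)(C)OO
Why: SeO2-mediated allylic hydroxylation is an ene reaction at the electron-richer C1=C10 alkene (C4=C5 is deactivated by its allylic acyloxy group) followed by a [2,3]-sigmatropic shift that delivers oxygen to C14 and rebuilds the alkene with CH2OH trans to C2, which is the ring-cis geometry of the target, as precedented for parthenolide-type E-1(10)-germacranolides.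

**Compound list**

1 | tert-butyl(but-3-yn-1-yloxy)dimethylsilane | C#CCCO[Si](C)(C)C(C)(C)C | starting material
2 | [(1E)-4-{[tert-butyl(dimethyl)silyl]oxy}-2-methylbut-1-en-1-yl]dimethylaluminium (alkenyldimethylalane) | C[Al](C)/C=C(\C)CCO[Si](C)(C)C(C)(C)C | intermediate
3 | lithium butyl[(1E)-4-{[tert-butyl(dimethyl)silyl]oxy}-2-methylbut-1-en-1-yl]dimethylaluminate (lithium alkenylalanate) | [Li+].CCCC[Al-](C)(C)/C=C(\C)CCO[Si](C)(C)C(C)(C)C | intermediate
4 | (3E)-6-{[tert-butyl(dimethyl)silyl]oxy}-4-methylhex-3-en-1-ol | OCC/C=C(\C)CCO[Si](C)(C)C(C)(C)C | intermediate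
5 | {[(3E)-6-bromo-3-methylhex-3-en-1-yl]oxy}(tert-butyl)dimethylsilane | BrCC/C=C(\C)CCO[Si](C)(C)C(C)(C)C | intermediate
6 | prop-2-yn-1-ol | C#CCO | starting material
7 | 3-bromoprop-1-ene | C=CCBr | starting material
8 | [(3E)-6-{[tert-butyl(dimethyl)silyl]oxy}-4-methylhex-3-en-1-yl]magnesium bromide | Br[Mg]CC/C=C(\C)CCO[Si](C)(C)C(C)(C)C | intermediate
9 | 4-[(3E)-6-{[tert-butyl(dimethyl)silyl]oxy}-4-methylhex-3-en-1-yl]-2,5-dihydro-1,2-oxamagnesole (cyclic alkenylmagnesium alkoxide) | [Mg]1OCC(CC/C=C(\C)CCO[Si](C)(C)C(C)(C)C)=C1 | intermediate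
10 | (2Z)-2-[(3E)-6-{[tert-butyl(dimethyl)silyl]oxy}-4-methylhex-3-en-1-yl]hexa-2,5-dien-1-ol | OC/C(CC/C=C(\C)CCO[Si](C)(C)C(C)(C)C)=C\CC=C | intermediate
11 | (2R)-3-chloro-2-hydroxy-2-methylpropanoic acid | OC(=O)[C@@](C)(O)CCl | starting material
12 | (2Z)-2-[(3E)-6-{[tert-butyl(dimethyl)silyl]oxy}-4-methylhex-3-en-1-yl]hexa-2,5-dien-1-yl (2R)-3-chloro-2-hydroxy-2-methylpropanoate | C=CC\C=C(/COC(=O)[C@@](C)(O)CCl)CC/C=C(\C)CCO[Si](C)(C)C(C)(C)C | intermediate
13 | methyl 2-(bromomethyl)prop-2-enoate | C=C(CBr)C(=O)OC | starting material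
14 | methyl (2Z,5Z,9E)-2-(bromomethyl)-12-{[tert-butyl(dimethyl)silyl]oxy}-6-({[(2R)-3-chloro-2-hydroxy-2-methylpropanoyl]oxy}methyl)-10-methyldodeca-2,5,9-trienoate | COC(=O)/C(CBr)=C/C\C=C(/COC(=O)[C@@](C)(O)CCl)CC/C=C(\C)CCO[Si](C)(C)C(C)(C)C | intermediate
15 | methyl (2Z,5Z,9E)-2-(bromomethyl)-6-({[(2R)-3-chloro-2-hydroxy-2-methylpropanoyl]oxy}methyl)-12-hydroxy-10-methyldodeca-2,5,9-trienoate | COC(=O)/C(CBr)=C/C\C=C(/COC(=O)[C@@](C)(O)CCl)CC/C=C(\C)CCO | intermediate
16 | methyl (2Z,5Z,9E)-2-(bromomethyl)-6-({[(2R)-3-chloro-2-hydroxy-2-methylpropanoyl]oxy}methyl)-10-methyl-12-oxododeca-2,5,9-trienoate | COC(=O)/C(CBr)=C/C\C=C(/COC(=O)[C@@](C)(O)CCl)CC/C=C(\C)CC=O | intermediate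
17 | methyl (7R,8S)-15-{[(2R)-3-chloro-2-hydroxy-2-methylpropanoyl]oxy}-8-(trimethylsilyloxy)germacra-1(10),4,11(13)-trien-12-oate, both ring alkenes ring-trans (macrocyclic silyl ether) | C[Si](C)(C)O[C@H]1C/C(C)=C/CC/C(COC(=O)[C@@](C)(O)CCl)=C/C[C@@H]1C(=C)C(=O)OC | intermediate
18 | methyl (7R,8S)-15-{[(2R)-3-chloro-2-hydroxy-2-methylpropanoyl]oxy}-8-hydroxygermacra-1(10),4,11(13)-trien-12-oate, both ring alkenes ring-trans (macrocyclic hydroxy ester) | O[C@H]1C/C(C)=C/CC/C(COC(=O)[C@@](C)(O)CCl)=C/C[C@@H]1C(=C)C(=O)OC | intermediate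
19 | (7R,8S)-15-{[(2R)-3-chloro-2-hydroxy-2-methylpropanoyl]oxy}germacra-1(10),4,11(13)-trien-12,8-olide, trans-fused lactone, C1=C10 ring-trans, C4=C5 ring-trans | C=C1C(=O)O[C@H]2C/C(C)=C/CC/C(COC(=O)[C@@](C)(O)CCl)=C/C[C@H]12 | intermediate
20 | (7R,8S)-15-{[(2R)-3-chloro-2-hydroxy-2-methylpropanoyl]oxy}-14-hydroxygermacra-1(10),4,11(13)-trien-12,8-olide, trans-fused lactone, C1=C10 ring-cis, C4=C5 ring-trans (CNP0239315.1) | C=C1C(=O)O[C@H]2C/C(CO)=C\CC/C(COC(=O)[C@@](C)(O)CCl)=C/C[C@H]12 | target

**Step count**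

Total steps: 9. Longest linear sequence: 9 steps (from 1; compounds 6, 7, 11 and 13 are bought).

**Three steps most likely to fail, with fallbacks**

Step 8 (the proposed new step). The asymmetric catalyst may give poor face selectivity, or turnover may be too slow at macrocyclisation dilution. The fallback uses known chemistry and sets out from 16. Stoichiometric CrCl2 (4 equiv) in THF/DMF at high dilution, followed by acid, is the established ligand-free chromium Barbier macrocyclisation–lactonisation. Because 16 already carries the (R) side chain, the ring forms as two diastereomers, 19 and its (7S,8R) ring diastereomer F6. These are separated by preparative HPLC and the route is rejoined at 19.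

Step 5 (cross-metathesis with a 1,1-disubstituted bromomethyl acrylate). It may stall or cause migration of the skipped diene. The fallback sets out from 5 and builds the C6–C7 bond by cross-coupling and the acrylate by Morita–Baylis–Hillman chemistry:
- The Grignard reagent from 5 is added to 6 as in step 3, but the alkenylmagnesium is quenched with iodine to give (2Z)-3-iodo-2-substituted allylic alcohol F1.
- EDC/DMAP esterification with 11 gives iodo ester F2.
- Negishi coupling with (1,3-dioxolan-2-ylmethyl)zinc bromide (Pd(PPh3)4, THF, 50 °C) gives dioxolane F3.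
- Acetal cleavage that spares the silyl ether (Et3SiOTf, 2,4,6-collidine, then H2O) gives β,γ-unsaturated aldehyde F4.
- Morita–Baylis–Hillman reaction with methyl acrylate (DABCO) gives allylic alcohol F5.
- NBS/Me2S converts F5 with allylic transposition into the rearranged primary bromide, which is 14, where the route is rejoined.

Step 9 (late allylic hydroxylation). Conversion may be low, or the kinetic [2,3] outcome may not be clean. The fallback sets out from 19 and replaces direct hydroxylation by an oxidation–reduction detour under thermodynamic control of the alkene geometry. SeO2 (1.5 equiv) in dioxane at 80 °C (or the step 9 mixture followed by MnO2) takes C14 to the conjugated 14-oxo enal F7, whose C1=C10 bond settles in the ring-cis form. Luche reduction (NaBH4, CeCl3·7H2O, MeOH, −40 °C) then reduces only the aldehyde and gives 20.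

Further compounds
F1 | step 5 | (2Z)-3-iodo-2-[(3E)-6-{[tert-butyl(dimethyl)silyl]oxy}-4-methylhex-3-en-1-yl]prop-2-en-1-ol | OC/C(CC/C=C(\C)CCO[Si](C)(C)C(C)(C)C)=C\I
F2 | step 5 | (2Z)-3-iodo-2-[(3E)-6-{[tert-butyl(dimethyl)silyl]oxy}-4-methylhex-3-en-1-yl]prop-2-en-1-yl (2R)-3-chloro-2-hydroxy-2-methylpropanoate | I\C=C(/COC(=O)[C@@](C)(O)CCl)CC/C=C(\C)CCO[Si](C)(C)C(C)(C)C
F3 | step 5 | (2Z)-4-(1,3-dioxolan-2-yl)-2-[(3E)-6-{[tert-butyl(dimethyl)silyl]oxy}-4-methylhex-3-en-1-yl]but-2-en-1-yl (2R)-3-chloro-2-hydroxy-2-methylpropanoate | O1CCOC1C\C=C(/COC(=O)[C@@](C)(O)CCl)CC/C=C(\C)CCO[Si](C)(C)C(C)(C)C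
F4 | step 5 | (2Z)-2-[(3E)-6-{[tert-butyl(dimethyl)silyl]oxy}-4-methylhex-3-en-1-yl]-5-oxopent-2-en-1-yl (2R)-3-chloro-2-hydroxy-2-methylpropanoate | O=CC\C=C(/COC(=O)[C@@](C)(O)CCl)CC/C=C(\C)CCO[Si](C)(C)C(C)(C)C
F5 | step 5 | methyl (5Z,9E)-12-{[tert-butyl(dimethyl)silyl]oxy}-6-({[(2R)-3-chloro-2-hydroxy-2-methylpropanoyl]oxy}methyl)-3-hydroxy-10-methyl-2-methylidenedodeca-5,9-dienoate (both C3 epimers) | COC(=O)C(=C)C(O)C\C=C(/COC(=O)[C@@](C)(O)CCl)CC/C=C(\C)CCO[Si](C)(C)C(C)(C)C
F6 | step 8 | (7S,8R)-15-{[(2R)-3-chloro-2-hydroxy-2-methylpropanoyl]oxy}germacra-1(10),4,11(13)-trien-12,8-olide, ring diastereomer of 19 | C=C1C(=O)O[C@@H]2C/C(C)=C/CC/C(COC(=O)[C@@](C)(O)CCl)=C/C[C@@H]12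
F7 | step 9 | (7R,8S)-15-{[(2R)-3-chloro-2-hydroxy-2-methylpropanoyl]oxy}-14-oxogermacra-1(10),4,11(13)-trien-12,8-olide, C1=C10 ring-cis | C=C1C(=O)O[C@H]2C/C(C=O)=C\CC/C(COC(=O)[C@@](C)(O)CCl)=C/C[C@H]12
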